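**Retrosynthetic overview**

- Feature: ring B of the target is a 3,5-dibromocatechol unit with its aryl ether on O1 (next to C6–H) and its free OH on O2 (next to C3–Br). In the twofold-symmetric isomer 2,2'-oxybis(3,5-dibromophenol) both rings carry the aryl group on O2. The target is therefore this isomer after a 1,2 shift of one aryl group from O2 to O1 of one catechol ring.
- Target ⇐ spiroketal dienone: reductive cleavage of the spiro C–O bond to the Br-flanked oxygen, with rearomatisation.
- Spiroketal dienone ⇐ symmetric bis-phenol: oxidative dearomatisation with trivalent iodine. The OH of one ring adds to the ether-bearing ortho carbon of the other ring and closes the only new ring, the five-membered 1,3-dioxole.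
- Symmetric bis-phenol ⇐ symmetric dialdehyde (double Baeyer–Villiger oxidation) ⇐ SNAr of 3,5-dibromosalicylaldehyde on 3,5-dibromo-2-fluorobenzaldehyde. Both benzene rings are bought.

Key step: step 3

Remark: the spiroketal dienone forms as a racemate at its spiro carbon and carries its ring bromines at C4' and C6' (C5 and C3 of the oxidised phenol). The target has no stereocentre. 3,5-Dibromo-2-fluorobenzaldehyde and 2,2'-oxydiphenol are assumed to be purchasable.

**Route**

Step 1
Reactants: 1 3,5-dibromo-2-hydroxybenzaldehyde (3,5-dibromosalicylaldehyde); 2 3,5-dibromo-2-fluorobenzaldehyde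
Product: 3 2,2'-oxybis(3,5-dibromobenzaldehyde)
Conditions: K2CO3, DMAc, 110 °C
Reagents that add atoms: none
Why: Nucleophilic aromatic substitution (SNAr), in which the phenoxide of 1 displaces fluoride from C2 of 2, a carbon activated by the ortho formyl group and by the ortho and para bromines, while the four aryl bromides, far poorer leaving groups in this addition–elimination, stay in place.

Step 2
Reactants: 3 2,2'-oxybis(3,5-dibromobenzaldehyde)
Product: 5 2,2'-oxybis(3,5-dibromophenol), via bis-formate ester 4 (not isolated)
Conditions: mCPBA, CH2Cl2, 40 °C; then HCl (cat.), MeOH, rt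
Reagents that add atoms: mCPBA (3-chloroperoxybenzoic acid), OOC(=O)c1cccc(Cl)c1
Why: Baeyer–Villiger oxidation of an aryl aldehyde in the Dakin sense, in which the ortho aryloxy oxygen makes the aryl group migrate in the Criegee intermediate so that each CHO becomes an O-formyl group; acid-catalysed methanolysis then frees both phenols without forming a phenoxide that could close onto an ortho C–Br bond.

Step 3
Reactants: 5 2,2'-oxybis(3,5-dibromophenol)
Product: 6 rac-4,4',6,6'-tetrabromospiro[1,3-benzodioxole-2,1'-cyclohexa-3',5'-dien]-2'-one
Conditions: PhI(OAc)2 (1.1 equiv), (CF3)2CHOH–CH2Cl2, 0 °C, 0.02 M; short silica plug, used at once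
Reagents that add atoms: none
Why: Ligand exchange of one phenol OH (on C1) at trivalent iodine, then loss of iodobenzene and acetate, leaves a phenoxenium-type cation whose charge sits mainly on C2, the ortho carbon carrying the ether oxygen, and the OH of the other ring adds there to form the new aryl O–C bond. The closest known reactions are the PhI(OAc)2-mediated dearomatising spiroketalisation of 2-alkoxyphenols with a tethered hydroxyl (ortho-quinone monoketal formation) and the oxidative closure of 2,2'-methylenebisphenols to spiro dienones by attack of one phenol oxygen on the ortho ipso carbon of the other ring. The single ring closed is the five-membered 1,3-dioxole, formed by 5-exo-trig spirocyclisation from the attacking oxygen, its two aryl carbons, the ether oxygen and C2. The spiro carbon is the only new stereocentre; nothing controls it, 6 forms as the racemate, and the centre returns to sp2 in step 4. The step needs attack at C2 and not at C4, at C6 or by an outside nucleophile: only C2 is within reach of the tethered oxygen, its oxygen substituent stabilises the charge there, and the weakly nucleophilic fluoroalcohol at high dilution offers no competitor. Because 5 is twofold-symmetric, oxidation of either phenol gives the same spiroketal, and the bromines at C4' and C6' beside the bulky spiro ketal should slow the Diels–Alder dimerisation typical of cyclohexa-2,4-dienones long enough for direct use.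

Step 4
Reactants: 6 rac-4,4',6,6'-tetrabromospiro[1,3-benzodioxole-2,1'-cyclohexa-3',5'-dien]-2'-one
Product: 7 3,5-dibromo-2-(3,5-dibromo-2-hydroxyphenoxy)phenol
Conditions: Zn dust, AcOH–THF, 0 °C to rt
Reagents that add atoms: none
Why: Reductive cleavage of an α-oxygenated ketone by zinc, in which two electrons enter the dienone, one ketal oxygen leaves as a phenoxide and the ring rearomatises; both spiro C–O bonds overlap equally with the carbonyl π system, so the better nucleofuge, the oxygen on C3a flanked by Br at C4 (an ortho,para-dibromophenoxide), should leave by a modest margin to give 7, while the other cleavage returns 5, which is separated by chromatography and put through step 3 again.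

**Compound list**

1 | 3,5-dibromo-2-hydroxybenzaldehyde | O=Cc1cc(Br)cc(Br)c1O | starting material
2 | 3,5-dibromo-2-fluorobenzaldehyde | O=Cc1cc(Br)cc(Br)c1F | starting material
3 | 2,2'-oxybis(3,5-dibromobenzaldehyde) | O=Cc1cc(Br)cc(Br)c1Oc1c(C=O)cc(Br)cc1Br | intermediate
4 | oxybis(3,5-dibromo-2,1-phenylene) diformate (bis-formate ester, not isolated) | O=COc1cc(Br)cc(Br)c1Oc1c(OC=O)cc(Br)cc1Br | intermediate
5 | 2,2'-oxybis(3,5-dibromophenol) | Oc1cc(Br)cc(Br)c1Oc1c(O)cc(Br)cc1Br | intermediate
6 | rac-4,4',6,6'-tetrabromospiro[1,3-benzodioxole-2,1'-cyclohexa-3',5'-dien]-2'-one (racemic at the spiro carbon) | O=C1C=C(Br)C=C(Br)C12Oc3cc(Br)cc(Br)c3O2 | intermediate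
7 | 3,5-dibromo-2-(3,5-dibromo-2-hydroxyphenoxy)phenol | Oc1cc(Br)cc(Br)c1Oc1cc(Br)cc(Br)c1O | target

**Step count**

Total steps: 4. Longest linear sequence: 4 steps (from 1 or 2).

**Steps most likely to fail**

Step 3. The electron-poor phenol may resist oxidation, the cation may be captured by acetate or by a second molecule, or the dienone may be lost through dimerisation or hydrolysis before it is reduced. The fallback gives up the aryl shift, sets out from 2 and comes back to the route at 7. SNAr of excess catechol on 2 (K2CO3, DMAc, 80 °C) should give 3,5-dibromo-2-(2-hydroxyphenoxy)benzaldehyde F1. Br2 (2 equiv) in AcOH should then brominate only the free-phenol ring, para and ortho to its OH, because the benzaldehyde ring is deactivated and has no open position ortho or para to oxygen. This gives 3,5-dibromo-2-(3,5-dibromo-2-hydroxyphenoxy)benzaldehyde F2. Baeyer–Villiger oxidation with mCPBA gives 3,5-dibromo-2-(3,5-dibromo-2-hydroxyphenoxy)phenyl formate F3, and methanolysis (HCl cat., MeOH) gives 7.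

Step 4. Electron transfer may expel the unflanked ketal oxygen preferentially and so return mainly 5, or zinc may strip bromine from the dienone. The fallback uses the complementary symmetric isomer, in which that same preference leads to the target. It sets out from none of the numbered compounds: purchased 2,2'-oxydiphenol (Oc1ccccc1Oc1ccccc1O) takes the place of 1 and 2, and it comes back to the route at 7. Br2 (4 equiv) in AcOH should brominate ortho and para to each OH to give 6,6'-oxybis(2,4-dibromophenol) F4. PhI(OAc)2 under the conditions of step 3 should close rac-3',4,5',6-tetrabromospiro[1,3-benzodioxole-2,1'-cyclohexa-3',5'-dien]-2'-one F5. In F5 the original ether oxygen is the unflanked one, so zinc in AcOH gives 7 when that oxygen leaves and returns F4 when the flanked one leaves.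

Step 1. The weakly nucleophilic, doubly ortho-substituted phenoxide of 1 may be too slow to displace fluoride from a carbon flanked by Br and CHO, so the tetra-ortho-substituted ether forms poorly while 2 is consumed in side reactions. The fallback makes the ether with one ortho substituent fewer and adds the last bromine afterwards; it sets out from 1 and comes back to the route at 3. SNAr of 1 on purchased 5-bromo-2-fluorobenzaldehyde (O=Cc1cc(Br)ccc1F) with K2CO3 in DMAc at 120 °C should give 3,5-dibromo-2-(4-bromo-2-formylphenoxy)benzaldehyde F6. NBS in concentrated H2SO4 should then brominate the one open position ortho to the ether oxygen, which is also meta to CHO, to give 3.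

**Further compounds**

F1 | step 3 | 3,5-dibromo-2-(2-hydroxyphenoxy)benzaldehyde | O=Cc1cc(Br)cc(Br)c1Oc1ccccc1O
F2 | step 3 | 3,5-dibromo-2-(3,5-dibromo-2-hydroxyphenoxy)benzaldehyde | O=Cc1cc(Br)cc(Br)c1Oc1cc(Br)cc(Br)c1O
F3 | step 3 | 3,5-dibromo-2-(3,5-dibromo-2-hydroxyphenoxy)phenyl formate | O=COc1cc(Br)cc(Br)c1Oc1cc(Br)cc(Br)c1O
F4 | step 4 | 6,6'-oxybis(2,4-dibromophenol) | Oc1c(Br)cc(Br)cc1Oc1cc(Br)cc(Br)c1O
F5 | step 4 | rac-3',4,5',6-tetrabromospiro[1,3-benzodioxole-2,1'-cyclohexa-3',5'-dien]-2'-one | O=C1C(Br)=CC(Br)=CC12Oc3cc(Br)cc(Br)c3O2
F6 | step 1 | 3,5-dibromo-2-(4-bromo-2-formylphenoxy)benzaldehyde | O=Cc1cc(Br)cc(Br)c1Oc1ccc(Br)cc1C=O
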